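## Retrosynthetic overview

1. The nitrogen ring is closed last by Bischler–Napieralski cyclisation of an N-acetyl (S)-arylisopropylamine with the naphthol masked as its acetate; C-3 comes from L-alaninol through aziridine opening by an aryl Grignard reagent.
2. The naphthol ring (the ring carrying OH and the biaryl bond) comes from ring-closing metathesis and tautomerisation of an aryl 1-aryl-allyl ketone with an ortho-vinyl group.
3. That ketone comes from a homoallylic alcohol made by intermolecular indium-mediated allylation of 2-ethenyl-6-methoxy-4-methylbenzaldehyde with the γ-aryl allyl bromide of the amine fragment. This is the fragment-joining C–C bond (future C-1/C-2 of the naphthalene).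
4. The allyl bromide is built by ortho-lithiation/formylation, HWE olefination, reduction and bromination; the aldehyde by ortho-lithiation/formylation and Suzuki vinylation of 3-bromo-5-methylanisole.
5. Ring order: second naphthalene ring first, then the dihydropyridine ring.

Assumption: the biaryl axis carries no stereodescriptor in the given structure, so only C-3 (S) is controlled and the axis is taken as it forms.

## Route

Step 1
Reactants: 1 tert-butyl (S)-(1-hydroxypropan-2-yl)carbamate (N-Boc-L-alaninol)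
Product: 3 tert-butyl (S)-2-methylaziridine-1-carboxylate, via O-tosylate 2 (not isolated)
Conditions: TsCl, KOH (powdered), THF, reflux
Reagents that add atoms: none
Why: O-tosylation of the primary alcohol followed by intramolecular SN2 N-alkylation (Wenker-type aziridine synthesis) closes the ring at CH2, so the (S) centre from L-alanine is untouched.

Step 2
Reactants: 4 1-bromo-3,5-dimethoxybenzene; 3 tert-butyl (S)-2-methylaziridine-1-carboxylate
Product: 6 tert-butyl (S)-[1-(3,5-dimethoxyphenyl)propan-2-yl]carbamate, via Grignard reagent 5 (not isolated)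
Conditions: Mg, THF; then CuBr·SMe2 (10 mol %), 3, THF, −30 °C to rt; aq. NH4Cl
Reagents that add atoms: none
Why: Copper-catalysed Grignard opening of the activated N-Boc aziridine is an SN2 attack at the unsubstituted CH2, so the (S) centre is carried over unchanged.

Step 3
Reactants: 6 tert-butyl (S)-[1-(3,5-dimethoxyphenyl)propan-2-yl]carbamate
Product: 8 tert-butyl (S)-[1-(4-formyl-3,5-dimethoxyphenyl)propan-2-yl]carbamate, via dilithio species 7 (not isolated)
Conditions: n-BuLi (2.4 equiv), THF, −78 to 0 °C; DMF; aq. NH4Cl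
Reagents that add atoms: N,N-dimethylformamide, CN(C)C=O
Why: Directed ortho-metalation: after N–H deprotonation the second equivalent of n-BuLi lithiates the doubly activated position between the two methoxy groups, and DMF formylates it.

Step 4
Reactants: 8 tert-butyl (S)-[1-(4-formyl-3,5-dimethoxyphenyl)propan-2-yl]carbamate
Product: 9 ethyl (E)-3-[4-[(2S)-2-(tert-butoxycarbonylamino)propyl]-2,6-dimethoxyphenyl]prop-2-enoate
Conditions: (EtO)2P(O)CH2CO2Et, NaH, THF, 0 °C to rt
Reagents that add atoms: triethyl phosphonoacetate, CCOC(=O)CP(=O)(OCC)OCC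
Why: Horner–Wadsworth–Emmons olefination of an aryl aldehyde with a stabilised phosphonate gives the (E)-cinnamate reliably.

Step 5
Reactants: 9 ethyl (E)-3-[4-[(2S)-2-(tert-butoxycarbonylamino)propyl]-2,6-dimethoxyphenyl]prop-2-enoate
Product: 11 ethyl (E)-3-[4-[(2S)-2-acetamidopropyl]-2,6-dimethoxyphenyl]prop-2-enoate, via amine hydrochloride 10 (not isolated)
Conditions: HCl (4 M in dioxane), rt; evaporate; Ac2O, Et3N, CH2Cl2, 0 °C to rt
Reagents that add atoms: acetic anhydride, CC(=O)OC(C)=O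
Why: Acidolytic Boc cleavage and N-acetylation install the amide needed for the final ring closure at a stage where the molecule still tolerates acid; the stereocentre is not involved.

Step 6
Reactants: 11 ethyl (E)-3-[4-[(2S)-2-acetamidopropyl]-2,6-dimethoxyphenyl]prop-2-enoate
Product: 12 N-[(2S)-1-[4-[(E)-3-hydroxyprop-1-enyl]-3,5-dimethoxyphenyl]propan-2-yl]acetamide
Conditions: i-Bu2AlH (3.5 equiv), CH2Cl2, −78 °C; aq. KNaC4H4O6
Reagents that add atoms: none
Why: 1,2-Reduction of the conjugated ester by the aluminium hydride at −78 °C gives the allylic alcohol, while the N-metalated secondary amide is not reduced at this temperature.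

Step 7
Reactants: 12 N-[(2S)-1-[4-[(E)-3-hydroxyprop-1-enyl]-3,5-dimethoxyphenyl]propan-2-yl]acetamide
Product: 13 N-[(2S)-1-[4-[(E)-3-bromoprop-1-enyl]-3,5-dimethoxyphenyl]propan-2-yl]acetamide
Conditions: CBr4, PPh3, CH2Cl2, −20 to 0 °C; short filtration, used at once
Reagents that add atoms: carbon tetrabromide, BrC(Br)(Br)Br
Why: Appel bromination converts the primary allylic alcohol under neutral conditions, which suits this ionisation-prone electron-rich cinnamyl bromide.

Step 8
Reactants: 14 1-bromo-3-methoxy-5-methylbenzene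
Product: 16 2-bromo-6-methoxy-4-methylbenzaldehyde, via aryllithium 15 (not isolated)
Conditions: LiN(i-Pr)2, THF, −78 °C; DMF, −78 °C; aq. NH4Cl
Reagents that add atoms: N,N-dimethylformamide, CN(C)C=O
Why: Directed ortho-lithiation with the amide base (no Br–Li exchange) removes the most acidic proton, flanked by Br and OMe, and formylation at −78 °C outruns aryne formation.

Step 9
Reactants: 16 2-bromo-6-methoxy-4-methylbenzaldehyde
Product: 17 2-ethenyl-6-methoxy-4-methylbenzaldehyde
Conditions: CH2=CH–Bpin, PdCl2(dppf) (3 mol %), K2CO3, dioxane/H2O, 90 °C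
Reagents that add atoms: vinylboronic acid pinacol ester, C=CB1OC(C)(C)C(C)(C)O1
Why: Suzuki–Miyaura coupling of an aldehyde-activated aryl bromide with a vinylboronate is a standard entry to 2-vinylbenzaldehydes.

Step 10
Reactants: 13 N-[(2S)-1-[4-[(E)-3-bromoprop-1-enyl]-3,5-dimethoxyphenyl]propan-2-yl]acetamide; 17 2-ethenyl-6-methoxy-4-methylbenzaldehyde
Product: 19 N-[(2S)-1-[4-[1-(2-ethenyl-6-methoxy-4-methylphenyl)-1-hydroxybut-3-en-2-yl]-3,5-dimethoxyphenyl]propan-2-yl]acetamide (diastereomer mixture), via allylindium reagent 18 (not isolated)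
Conditions: In powder (1.5 equiv), DMF, rt; aq. NH4Cl
Reagents that add atoms: none
Why: Barbier-type indium-mediated carbonyl allylation: the allylindium adds through its γ-carbon in a six-membered transition state to give the branched homoallylic alcohol, forming the future C-1/C-2 bond of the naphthalene; the two new centres (mainly anti) need no control because both are erased in steps 11 and 12.

Step 11
Reactants: 19 N-[(2S)-1-[4-[1-(2-ethenyl-6-methoxy-4-methylphenyl)-1-hydroxybut-3-en-2-yl]-3,5-dimethoxyphenyl]propan-2-yl]acetamide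
Product: 20 N-[(2S)-1-[4-[1-(2-ethenyl-6-methoxy-4-methylphenyl)-1-oxobut-3-en-2-yl]-3,5-dimethoxyphenyl]propan-2-yl]acetamide
Conditions: Dess–Martin periodinane, CH2Cl2, 0 °C to rt; crude product used directly
Reagents that add atoms: none
Why: Dess–Martin oxidation of the secondary benzylic alcohol is base-free, so the β,γ-unsaturated ketone is obtained without the alkene moving into conjugation.

Step 12
Reactants: 20 N-[(2S)-1-[4-[1-(2-ethenyl-6-methoxy-4-methylphenyl)-1-oxobut-3-en-2-yl]-3,5-dimethoxyphenyl]propan-2-yl]acetamide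
Product: 22 N-[(2S)-1-[4-(1-hydroxy-8-methoxy-6-methylnaphthalen-2-yl)-3,5-dimethoxyphenyl]propan-2-yl]acetamide, via naphthalen-1(2H)-one 21 (not isolated)
Conditions: second-generation Grubbs catalyst RuCl2(=CHPh)(H2IMes)(PCy3) (5 mol %), CH2Cl2, 40 °C
Reagents that add atoms: none
Why: Ring-closing metathesis of the styrene and the terminal vinyl group forms the six-membered ring with loss of ethene, and the resulting 2-aryl-naphthalen-1(2H)-one enolises irreversibly to the aromatic 1-naphthol.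

Step 13
Reactants: 22 N-[(2S)-1-[4-(1-hydroxy-8-methoxy-6-methylnaphthalen-2-yl)-3,5-dimethoxyphenyl]propan-2-yl]acetamide
Product: 23 2-[4-[(2S)-2-acetamidopropyl]-2,6-dimethoxyphenyl]-8-methoxy-6-methylnaphthalen-1-yl acetate
Conditions: Ac2O, pyridine, DMAP (cat.), rt to 40 °C
Reagents that add atoms: acetic anhydride, CC(=O)OC(C)=O
Why: DMAP-catalysed O-acetylation masks the naphthol so that POCl3 cannot phosphorylate it in the next step.

Step 14
Reactants: 23 2-[4-[(2S)-2-acetamidopropyl]-2,6-dimethoxyphenyl]-8-methoxy-6-methylnaphthalen-1-yl acetate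
Product: 25 2-[(3S)-6,8-dimethoxy-1,3-dimethyl-3,4-dihydroisoquinolin-7-yl]-8-methoxy-6-methylnaphthalen-1-yl acetate, via imidoyl chloride 24 (not isolated)
Conditions: POCl3 (3 equiv), MeCN, 80 °C; aq. NaHCO3
Reagents that add atoms: none
Why: Bischler–Napieralski cyclodehydration: the activated amide attacks the ring position ortho to one methoxy and para to the other (the two candidate positions are equivalent), closing the 3,4-dihydroisoquinoline without touching C-3.

Step 15
Reactants: 25 2-[(3S)-6,8-dimethoxy-1,3-dimethyl-3,4-dihydroisoquinolin-7-yl]-8-methoxy-6-methylnaphthalen-1-yl acetate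
Product: 26 2-[(3S)-6,8-dimethoxy-1,3-dimethyl-3,4-dihydroisoquinolin-7-yl]-8-methoxy-6-methylnaphthalen-1-ol
Conditions: K2CO3 (0.2 equiv), MeOH, 0 °C to rt
Reagents that add atoms: none
Why: Base-catalysed methanolysis (transesterification) of the aryl acetate frees the naphthol under conditions that leave the cyclic imine and the methyl ethers alone.

## Compound list

1 | tert-butyl (S)-(1-hydroxypropan-2-yl)carbamate | C[C@H](NC(=O)OC(C)(C)C)CO | starting material
2 | (S)-2-(tert-butoxycarbonylamino)propyl 4-methylbenzenesulfonate | C[C@H](NC(=O)OC(C)(C)C)COS(=O)(=O)c1ccc(C)cc1 | intermediate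
3 | tert-butyl (S)-2-methylaziridine-1-carboxylate | C[C@H]1CN1C(=O)OC(C)(C)C | intermediate
4 | 1-bromo-3,5-dimethoxybenzene | COc1cc(Br)cc(OC)c1 | starting material
5 | (3,5-dimethoxyphenyl)magnesium bromide | COc1cc([Mg]Br)cc(OC)c1 | intermediate
6 | tert-butyl (S)-[1-(3,5-dimethoxyphenyl)propan-2-yl]carbamate | CC(C)(C)OC(=O)N[C@@H](C)Cc1cc(OC)cc(OC)c1 | intermediate
7 | N-lithio tert-butyl (S)-[1-(4-lithio-3,5-dimethoxyphenyl)propan-2-yl]carbamate | CC(C)(C)OC(=O)N([Li])[C@@H](C)Cc1cc(OC)c([Li])c(OC)c1 | intermediate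
8 | tert-butyl (S)-[1-(4-formyl-3,5-dimethoxyphenyl)propan-2-yl]carbamate | CC(C)(C)OC(=O)N[C@@H](C)Cc1cc(OC)c(C=O)c(OC)c1 | intermediate
9 | ethyl (E)-3-[4-[(2S)-2-(tert-butoxycarbonylamino)propyl]-2,6-dimethoxyphenyl]prop-2-enoate | CCOC(=O)/C=C/c1c(OC)cc(C[C@H](C)NC(=O)OC(C)(C)C)cc1OC | intermediate
10 | ethyl (E)-3-[4-[(2S)-2-aminopropyl]-2,6-dimethoxyphenyl]prop-2-enoate hydrochloride | CCOC(=O)/C=C/c1c(OC)cc(C[C@H](C)N)cc1OC.Cl | intermediate
11 | ethyl (E)-3-[4-[(2S)-2-acetamidopropyl]-2,6-dimethoxyphenyl]prop-2-enoate | CCOC(=O)/C=C/c1c(OC)cc(C[C@H](C)NC(C)=O)cc1OC | intermediate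
12 | N-[(2S)-1-[4-[(E)-3-hydroxyprop-1-enyl]-3,5-dimethoxyphenyl]propan-2-yl]acetamide | CC(=O)N[C@@H](C)Cc1cc(OC)c(/C=C/CO)c(OC)c1 | intermediate
13 | N-[(2S)-1-[4-[(E)-3-bromoprop-1-enyl]-3,5-dimethoxyphenyl]propan-2-yl]acetamide | CC(=O)N[C@@H](C)Cc1cc(OC)c(/C=C/CBr)c(OC)c1 | intermediate
14 | 1-bromo-3-methoxy-5-methylbenzene | COc1cc(C)cc(Br)c1 | starting material
15 | (2-bromo-6-methoxy-4-methylphenyl)lithium | COc1cc(C)cc(Br)c1[Li] | intermediate
16 | 2-bromo-6-methoxy-4-methylbenzaldehyde | COc1cc(C)cc(Br)c1C=O | intermediate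
17 | 2-ethenyl-6-methoxy-4-methylbenzaldehyde | COc1cc(C)cc(C=C)c1C=O | intermediate
18 | allylindium reagent from 13, drawn as the (E)-3-aryl-allyl indium dibromide (trivalent indium) | CC(=O)N[C@@H](C)Cc1cc(OC)c(/C=C/C[In](Br)Br)c(OC)c1 | intermediate
19 | N-[(2S)-1-[4-[1-(2-ethenyl-6-methoxy-4-methylphenyl)-1-hydroxybut-3-en-2-yl]-3,5-dimethoxyphenyl]propan-2-yl]acetamide (mixture at the two new centres, mainly anti) | CC(=O)N[C@@H](C)Cc1cc(OC)c(C(C=C)C(O)c2c(OC)cc(C)cc2C=C)c(OC)c1 | intermediate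
20 | N-[(2S)-1-[4-[1-(2-ethenyl-6-methoxy-4-methylphenyl)-1-oxobut-3-en-2-yl]-3,5-dimethoxyphenyl]propan-2-yl]acetamide (epimer mixture at the ketone α-carbon) | CC(=O)N[C@@H](C)Cc1cc(OC)c(C(C=C)C(=O)c2c(OC)cc(C)cc2C=C)c(OC)c1 | intermediate
21 | N-[(2S)-1-[3,5-dimethoxy-4-(8-methoxy-6-methyl-1-oxo-1,2-dihydronaphthalen-2-yl)phenyl]propan-2-yl]acetamide | CC(=O)N[C@@H](C)Cc1cc(OC)c(C2C=Cc3cc(C)cc(OC)c3C2=O)c(OC)c1 | intermediate
22 | N-[(2S)-1-[4-(1-hydroxy-8-methoxy-6-methylnaphthalen-2-yl)-3,5-dimethoxyphenyl]propan-2-yl]acetamide | CC(=O)N[C@@H](C)Cc1cc(OC)c(-c2ccc3cc(C)cc(OC)c3c2O)c(OC)c1 | intermediate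
23 | 2-[4-[(2S)-2-acetamidopropyl]-2,6-dimethoxyphenyl]-8-methoxy-6-methylnaphthalen-1-yl acetate | CC(=O)N[C@@H](C)Cc1cc(OC)c(-c2ccc3cc(C)cc(OC)c3c2OC(C)=O)c(OC)c1 | intermediate
24 | 2-[4-[(2S)-2-(1-chloroethylideneamino)propyl]-2,6-dimethoxyphenyl]-8-methoxy-6-methylnaphthalen-1-yl acetate | CC(Cl)=N[C@@H](C)Cc1cc(OC)c(-c2ccc3cc(C)cc(OC)c3c2OC(C)=O)c(OC)c1 | intermediate
25 | 2-[(3S)-6,8-dimethoxy-1,3-dimethyl-3,4-dihydroisoquinolin-7-yl]-8-methoxy-6-methylnaphthalen-1-yl acetate | COc1cc2c(c(OC)c1-c1ccc3cc(C)cc(OC)c3c1OC(C)=O)C(C)=N[C@@H](C)C2 | intermediate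
26 | 2-[(3S)-6,8-dimethoxy-1,3-dimethyl-3,4-dihydroisoquinolin-7-yl]-8-methoxy-6-methylnaphthalen-1-ol | COc1cc2c(c(OC)c1-c1ccc3cc(C)cc(OC)c3c1O)C(C)=N[C@@H](C)C2 | target

## Step count and risks

Total steps: 15. Longest linear sequence: 13 (steps 1–7, then 10–15); steps 8–9 make the second fragment.

**Step 10 (allylation).** The electron-rich bromide 13 may decompose, or the hindered allylindium may give the linear α-adduct. The fallback sets out from allylic alcohol 12. Palladium-catalysed borylation (B2pin2, Pd(MeCN)4(BF4)2 cat., DMSO/MeOH, 50 °C) turns it into the allylboronate N-[(2S)-1-[3,5-dimethoxy-4-[(E)-3-(4,4,5,5-tetramethyl-1,3,2-dioxaborolan-2-yl)prop-1-enyl]phenyl]propan-2-yl]acetamide F1. Heating F1 with aldehyde 17 in toluene at 60–80 °C adds through a closed chair transition state that allows only γ-attack. This comes back to the route at alcohol 19 and bypasses step 7.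

**Step 3 (ortho-lithiation of the N–H carbamate).** Lithiation may be incomplete or misdirected. The fallback sets out from aziridine 3 and brings the formyl carbon in with the aryl nucleophile. Bought 4-bromo-2,6-difluorobenzaldehyde F2 is treated with NaOMe in MeOH (double SNAr ortho to the aldehyde) to give 4-bromo-2,6-dimethoxybenzaldehyde F3. Ethylene glycol and TsOH in toluene protect it as 2-(4-bromo-2,6-dimethoxyphenyl)-1,3-dioxolane F4. Mg in THF gives [4-(1,3-dioxolan-2-yl)-3,5-dimethoxyphenyl]magnesium bromide F5, which opens 3 under CuBr·SMe2 catalysis to tert-butyl (S)-[1-[4-(1,3-dioxolan-2-yl)-3,5-dimethoxyphenyl]propan-2-yl]carbamate F6. Pyridinium tosylate in wet acetone unmasks the aldehyde, and the route is rejoined at 8.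

**Step 11 (oxidation to the β,γ-unsaturated ketone).** Ketone 20 may isomerise into conjugation before it can be cyclised. The fallback sets out from alcohol 19 and reverses the order. Ring-closing metathesis with the same ruthenium catalyst first gives N-[(2S)-1-[4-(1-hydroxy-8-methoxy-6-methyl-1,2-dihydronaphthalen-2-yl)-3,5-dimethoxyphenyl]propan-2-yl]acetamide F7. Oxidation of F7 with MnO2 in CH2Cl2 gives naphthalenone 21, which tautomerises, and the route is rejoined at naphthol 22.

## Further compounds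

F1 | step 10 | N-[(2S)-1-[3,5-dimethoxy-4-[(E)-3-(4,4,5,5-tetramethyl-1,3,2-dioxaborolan-2-yl)prop-1-enyl]phenyl]propan-2-yl]acetamide | CC(=O)N[C@@H](C)Cc1cc(OC)c(/C=C/CB2OC(C)(C)C(C)(C)O2)c(OC)c1
F2 | step 3 | 4-bromo-2,6-difluorobenzaldehyde (bought) | O=Cc1c(F)cc(Br)cc1F
F3 | step 3 | 4-bromo-2,6-dimethoxybenzaldehyde | COc1cc(Br)cc(OC)c1C=O
F4 | step 3 | 2-(4-bromo-2,6-dimethoxyphenyl)-1,3-dioxolane | COc1cc(Br)cc(OC)c1C1OCCO1
F5 | step 3 | [4-(1,3-dioxolan-2-yl)-3,5-dimethoxyphenyl]magnesium bromide | COc1cc([Mg]Br)cc(OC)c1C1OCCO1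
F6 | step 3 | tert-butyl (S)-[1-[4-(1,3-dioxolan-2-yl)-3,5-dimethoxyphenyl]propan-2-yl]carbamate | CC(C)(C)OC(=O)N[C@@H](C)Cc1cc(OC)c(C2OCCO2)c(OC)c1
F7 | step 11 | N-[(2S)-1-[4-(1-hydroxy-8-methoxy-6-methyl-1,2-dihydronaphthalen-2-yl)-3,5-dimethoxyphenyl]propan-2-yl]acetamide | CC(=O)N[C@@H](C)Cc1cc(OC)c(C2C=Cc3cc(C)cc(OC)c3C2O)c(OC)c1
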